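**Strategy.** Ring B (C5–C10, eudesmane numbering) is grown from a five-membered ring, the cyclopentene of limonene-derived (S)-1-acetyl-4-isopropenylcyclopentene. C10, carrying its methyl and C1, is first laid across the C5=C9 bond as a cyclopropane while ring A closes as a cyclohexanone. The key step then cuts the cyclopropane bond C5–C9 reductively. The feature exploited is the sp2 carbon C4 of ring A next to the ring-fusion carbon C5: as a ketone, only the C5–C9 bond overlaps its π system. One operation turns the bicyclo[3.1.0]hexane into ring B, keeps quaternary C10 and leaves the C4 carbonyl for the C3=C4–C15 unit. C7 is corrected later by equilibration.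

Key step: step 6

Remark on the chemistry: eudesmane numbering is used throughout. C10 is the quaternary ring-fusion carbon with the methyl, C5 the ring-fusion CH, C7 the carbon bearing C11(=C13H2)–C12O2H, and C4 the alkene carbon bearing C15H2O. Ring A is C1–C5 plus C10, ring B is C5–C10, and β is the face of the C10 methyl. Compounds 14–16 are drawn with 5α-H; the C5 epimer would converge on 17 in step 7. The C7 centre taken from limonene is used to set C10 and is then deliberately inverted in step 7.

Step 1
Reactants: 1 (R)-(+)-limonene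
Product: 3 (3R)-6-oxo-3-(prop-1-en-2-yl)heptanal, via limonene ring ozonide 2 (not isolated)
Conditions: O3 (1 equiv), CH2Cl2, −78 °C; PPh3, −78 °C → rt
Reagents that add atoms: ozone, [O-][O+]=O
Why: Ozonolysis; ozone should attack the electron-rich trisubstituted ring alkene well before the 1,1-disubstituted isopropenyl group, so the ring is opened between C1 and C2 of limonene and the stereocentre is untouched.

Step 2
Reactants: 3 (3R)-6-oxo-3-(prop-1-en-2-yl)heptanal
Product: 4 (S)-1-[4-(prop-1-en-2-yl)cyclopent-1-en-1-yl]ethan-1-one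
Conditions: piperidine, AcOH, toluene, reflux (Dean–Stark)
Reagents that add atoms: none
Why: Intramolecular aldol condensation under amine–acid catalysis; the ketone α-methylene adds to the aldehyde with five-ring closure and dehydration gives the conjugated acetylcyclopentene, the stereocentre being non-enolisable (its descriptor changes to S only through priorities).

Step 3
Reactants: 4 (S)-1-[4-(prop-1-en-2-yl)cyclopent-1-en-1-yl]ethan-1-one; 5 2-(2-bromoethyl)-2-methyl-1,3-dioxolane
Product: 7 4-(2-methyl-1,3-dioxolan-2-yl)-1-[(S)-4-(prop-1-en-2-yl)cyclopent-1-en-1-yl]butan-1-one, via lithium enolate 6 (not isolated)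
Conditions: LiN(iPr)2, THF, −78 °C; then 5, DMPU, −78 → 0 °C
Reagents that add atoms: 5 2-(2-bromoethyl)-2-methyl-1,3-dioxolane, CC1(CCBr)OCCO1
Why: Kinetic α′-deprotonation of the methyl ketone and SN2 enolate alkylation with the primary bromide, a masked 3-oxobutyl unit, add C2, C1, C10 and the C10 methyl.

Step 4
Reactants: 7 ketal enone
Product: 9 5-(p-toluenesulfonylhydrazone) of 1-[(S)-4-(prop-1-en-2-yl)cyclopent-1-en-1-yl]hexane-1,5-dione, via diketone 8 (not isolated)
Conditions: 1 M HCl, THF, rt; then NaOAc, TsNHNH2, MeOH, rt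
Reagents that add atoms: p-toluenesulfonyl hydrazide, Cc1ccc(cc1)S(=O)(=O)NN
Why: Acetal hydrolysis followed by hydrazone formation, which should occur at the saturated methyl ketone much faster than at the conjugated, α-branched cyclopentenyl ketone.

Step 5
Reactants: 9 tosylhydrazone
Product: 12 tricyclic cyclopropyl ketone, via diazoalkane 10 (not isolated), via 1-pyrazoline 11 (not isolated)
Conditions: K2CO3, 1,4-dioxane, 110 °C; then hν (350 nm), rt
Reagents that add atoms: none
Why: Bamford–Stevens generation of the diazoalkane, intramolecular 1,3-dipolar cycloaddition to the enone C5=C9 and photochemical loss of N2 from the pyrazoline (either regiochemical sense of addition leads to the same cyclopropane) close ring A and the cyclopropane; the tether forces C1 cis to C4, so the C10 methyl is endo, and this endo methyl should direct addition to the face anti to the C7 isopropenyl group, which sets C5, C9 and C10 relative to C7.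

Step 6
Reactants: 12 tricyclic cyclopropyl ketone
Product: 14 15-nor-7-epi-eudesm-11-en-4-one, via lithium enolate 13 (not isolated)
Conditions: Li (2.5 equiv), NH3(l)–THF, t-BuOH (1 equiv), −78 °C; then NH4Cl
Reagents that add atoms: none
Why: Dissolving-metal cleavage of a cyclopropyl ketone: electron transfer to the C4 carbonyl gives a ketyl that opens the adjacent cyclopropane bond C5–C9, leaving lithium enolate 13 and a C9 radical that is reduced and protonated to CH2. No ring bond is formed: ring B (C5–C6–C7–C8–C9–C10) results when the cyclopentane C5–C6–C7–C8–C9 and the cyclopropane lose their shared bond, so C10 ends up inserted between C5 and C9. The closest known reaction type is the lithium–ammonia reduction of bicyclo[4.1.0]heptan-2-ones, which cleave the cyclopropane bond lying outside the six-membered ring. The step needs regioselectivity between C5–C9 and C5–C10: ring A holds C5–C10 near the nodal plane of the carbonyl π system while C5–C9 overlaps with it, and cleaving C5–C9 gives a secondary, not a tertiary, carbanion. C10 keeps the configuration it had in the cyclopropane (methyl endo, hence β and axial on ring B), while C5 is set by protonation of the enolate and is equilibrated in step 7. The isopropenyl group and the enolate should resist further reduction.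

Step 7
Reactants: 14 15-nor-7-epi-eudesm-11-en-4-one
Product: 17 12,15-dinoreudesmane-4,11-dione, via ozonide 15 (not isolated), via 7-epi-diketone 16 (not isolated)
Conditions: O3, CH2Cl2, −78 °C; PPh3; then NaOMe (cat.), MeOH, 0 °C → rt
Reagents that add atoms: ozone, [O-][O+]=O
Why: Ozonolysis of the only C=C bond unmasks the C7 acetyl group, and base-mediated epimerisation then equilibrates C7 (next to the acetyl) and C5 (next to the C4 ketone) to the favoured trans-decalin with equatorial 7β-acetyl, which inverts the limonene-derived centre to the natural configuration; the minor 7-epimer can be resubmitted.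

Step 8
Reactants: 17 12,15-dinoreudesmane-4,11-dione
Product: 19 12,15-dinoreudesma-3,11(13)-diene-4,11-diyl bis(trifluoromethanesulfonate), via dipotassium bis-enolate 18 (not isolated)
Conditions: KN(SiMe3)2 (2.4 equiv), THF, −78 °C; PhNTf2, −78 → 0 °C
Reagents that add atoms: N-phenylbis(trifluoromethanesulfonimide), O=S(=O)(N(c1ccccc1)S(=O)(=O)C(F)(F)F)C(F)(F)F
Why: Double kinetic enolisation (C3 methylene instead of the hindered C5 methine, acetyl methyl instead of C7) and O-sulfonylation give both enol triflates with the double bonds at C3=C4 and C11=C13 and without touching C5 or C7.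

Step 9
Reactants: 19 bis(enol triflate)
Product: 20 2-(trimethylsilyl)ethyl 4-(trifluoromethanesulfonyloxy)-15-noreudesma-3,11(13)-dien-12-oate
Conditions: Pd(OAc)2 (cat.), PPh3, Et3N, Me3SiCH2CH2OH, CO (1 atm), DMF, rt, stopped when 19 is consumed
Reagents that add atoms: carbon monoxide, [C-]#[O+]; 2-(trimethylsilyl)ethanol, C[Si](C)(C)CCO
Why: Palladium-catalysed alkoxycarbonylation of an enol triflate; oxidative addition should be much faster at the unhindered terminal C11 triflate than at the ring triflate flanked by the C5 methine next to quaternary C10, so only C12 is installed.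

Step 10
Reactants: 20 mono-triflate ester
Product: 21 2-(trimethylsilyl)ethyl 15-hydroxyeudesma-3,11(13)-dien-12-oate
Conditions: Bu3SnCH2OH, Pd(PPh3)4 (cat.), LiCl, 1,4-dioxane, 90 °C
Reagents that add atoms: (tributylstannyl)methanol, CCCC[Sn](CCCC)(CCCC)CO
Why: Stille coupling of the remaining enol triflate with the hydroxymethyl stannane installs C15 as the allylic alcohol, the position of the C3=C4 bond being fixed by the triflate.

Step 11
Reactants: 22 4-(tert-butyldimethylsilyloxy)benzaldehyde; 23 methyl bis(2,2,2-trifluoroethyl)phosphonoacetate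
Product: 25 methyl (Z)-3-[4-(tert-butyldimethylsilyloxy)phenyl]acrylate, via potassium phosphonate 24 (not isolated)
Conditions: KN(SiMe3)2, 18-crown-6, THF, −78 °C; then 22
Reagents that add atoms: 23 methyl bis(2,2,2-trifluoroethyl)phosphonoacetate, COC(=O)CP(=O)(OCC(F)(F)F)OCC(F)(F)F
Why: Still–Gennari olefination; the electron-poor phosphonate eliminates fast from the kinetic adduct, which should give the (Z)-enoate from an aromatic aldehyde.

Step 12
Reactants: 25 methyl (Z)-3-[4-(tert-butyldimethylsilyloxy)phenyl]acrylate
Product: 26 (Z)-4-hydroxycinnamic acid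
Conditions: LiOH, THF–MeOH–H2O, rt, dark; then 1 M HCl
Reagents that add atoms: lithium hydroxide, [Li+].[OH-]
Why: Saponification cleaves the methyl ester and the base-labile aryl silyl ether in one operation without touching the Z double bond.

Step 13
Reactants: 21 allylic alcohol; 26 (Z)-4-hydroxycinnamic acid
Product: 27 2-(trimethylsilyl)ethyl 15-[(Z)-4-hydroxycinnamoyloxy]eudesma-3,11(13)-dien-12-oate
Conditions: PPh3, DIAD, THF, 0 °C → rt, dark
Reagents that add atoms: 26 (Z)-4-hydroxycinnamic acid, OC(=O)/C=C\c1ccc(O)cc1
Why: Mitsunobu esterification; the primary allylic alcohol is activated as its oxyphosphonium salt and displaced by the carboxylate, while the far less acidic phenol should stay free and the Z geometry is protected by low temperature and darkness.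

Step 14
Reactants: 27 coupled ester
Product: 28 15-[(Z)-4-hydroxycinnamoyloxy]eudesma-3,11(13)-dien-12-oic acid (target)
Conditions: Bu4NF, THF, 0 °C → rt, dark; dilute HCl work-up
Reagents that add atoms: none
Why: Fluoride-induced β-elimination of the 2-(trimethylsilyl)ethyl ester releases ethylene and the C12 acid under conditions that should leave the allylic (Z)-cinnamate and both alkenes intact.

**Compound list**

1 | (R)-(+)-limonene | CC1=CC[C@@H](CC1)C(C)=C | starting material
2 | secondary ozonide of the ring alkene of limonene (mixture at the two ozonide carbons) | CC12CC[C@@H](C(C)=C)CC(O1)OO2 | intermediate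
3 | (3R)-6-oxo-3-(prop-1-en-2-yl)heptanal | CC(=O)CC[C@H](CC=O)C(C)=C | intermediate
4 | (S)-1-[4-(prop-1-en-2-yl)cyclopent-1-en-1-yl]ethan-1-one | CC(=O)C1=CC[C@@H](C1)C(C)=C | intermediate
5 | 2-(2-bromoethyl)-2-methyl-1,3-dioxolane | CC1(CCBr)OCCO1 | starting material
6 | lithium enolate of 4 (cross-conjugated, at the acetyl methyl) | [Li+].[O-]C(=C)C1=CC[C@@H](C1)C(C)=C | intermediate
7 | 4-(2-methyl-1,3-dioxolan-2-yl)-1-[(S)-4-(prop-1-en-2-yl)cyclopent-1-en-1-yl]butan-1-one | CC1(CCCC(=O)C2=CC[C@@H](C2)C(C)=C)OCCO1 | intermediate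
8 | 1-[(S)-4-(prop-1-en-2-yl)cyclopent-1-en-1-yl]hexane-1,5-dione | CC(=O)CCCC(=O)C1=CC[C@@H](C1)C(C)=C | intermediate
9 | 5-(p-toluenesulfonylhydrazone) of 8 | CC(CCCC(=O)C1=CC[C@@H](C1)C(C)=C)=NNS(=O)(=O)c1ccc(C)cc1 | intermediate
10 | 5-diazo-1-[(S)-4-(prop-1-en-2-yl)cyclopent-1-en-1-yl]hexan-1-one | CC(=[N+]=[N-])CCCC(=O)C1=CC[C@@H](C1)C(C)=C | intermediate
11 | fused 1-pyrazoline: C10 bonded to C5, N=N bridging C10 and C9, on the face anti to the isopropenyl group | C[C@]12CCCC(=O)[C@@]1(C[C@@H](C(C)=C)C3)[C@H]3N=N2 | intermediate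
12 | 6-methyl-3-(prop-1-en-2-yl)tricyclo[4.4.0.0^{1,5}]decan-10-one: ring-A cyclohexanone (C4 ketone) fused at C5–C10 to the cyclopropane C5–C9–C10, which is fused at C5–C9 to the cyclopentane C5–C9; C10 methyl endo, C7 isopropenyl anti to the cyclopropane | C[C@]12CCCC(=O)[C@]13C[C@@H](C(C)=C)C[C@H]23 | intermediate
13 | lithium enolate (C4–O, C4=C5) of the ring-expanded ketone | [Li+].[O-]C1=C2C[C@@H](C(C)=C)CC[C@@]2(C)CCC1 | intermediate
14 | 15-nor-7-epi-eudesm-11-en-4-one: 4a-methyl-7-(prop-1-en-2-yl)octahydronaphthalen-1(2H)-one with 10β-methyl, 7α-isopropenyl, 5α-H as drawn | CC(=C)[C@H]1CC[C@@]2(C)CCCC(=O)[C@@H]2C1 | intermediate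
15 | secondary ozonide of the isopropenyl group of 14 (mixture at the ozonide carbon) | CC1(OCOO1)[C@H]1CC[C@@]2(C)CCCC(=O)[C@@H]2C1 | intermediate
16 | 7-epi-12,15-dinoreudesmane-4,11-dione (7α-acetyl) | CC(=O)[C@H]1CC[C@@]2(C)CCCC(=O)[C@@H]2C1 | intermediate
17 | 12,15-dinoreudesmane-4,11-dione: 7-acetyl-4a-methyloctahydronaphthalen-1(2H)-one with 5α-H, 7β-acetyl, 10β-methyl | CC(=O)[C@@H]1CC[C@@]2(C)CCCC(=O)[C@@H]2C1 | intermediate
18 | dipotassium bis-enolate of 17 (C3=C4 and C11=C13) | [K+].[K+].C=C([O-])[C@@H]1CC[C@@]2(C)CCC=C([O-])[C@@H]2C1 | intermediate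
19 | 12,15-dinoreudesma-3,11(13)-diene-4,11-diyl bis(trifluoromethanesulfonate) | C=C(OS(=O)(=O)C(F)(F)F)[C@@H]1CC[C@@]2(C)CCC=C(OS(=O)(=O)C(F)(F)F)[C@@H]2C1 | intermediate
20 | 2-(trimethylsilyl)ethyl 4-(trifluoromethanesulfonyloxy)-15-noreudesma-3,11(13)-dien-12-oate | C=C(C(=O)OCC[Si](C)(C)C)[C@@H]1CC[C@@]2(C)CCC=C(OS(=O)(=O)C(F)(F)F)[C@@H]2C1 | intermediate
21 | 2-(trimethylsilyl)ethyl 15-hydroxyeudesma-3,11(13)-dien-12-oate | C=C(C(=O)OCC[Si](C)(C)C)[C@@H]1CC[C@@]2(C)CCC=C(CO)[C@@H]2C1 | intermediate
22 | 4-(tert-butyldimethylsilyloxy)benzaldehyde | CC(C)(C)[Si](C)(C)Oc1ccc(C=O)cc1 | starting material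
23 | methyl bis(2,2,2-trifluoroethyl)phosphonoacetate | COC(=O)CP(=O)(OCC(F)(F)F)OCC(F)(F)F | starting material
24 | potassium salt of the carbanion of 23 | [K+].COC(=O)[CH-]P(=O)(OCC(F)(F)F)OCC(F)(F)F | intermediate
25 | methyl (Z)-3-[4-(tert-butyldimethylsilyloxy)phenyl]acrylate | COC(=O)/C=C\c1ccc(O[Si](C)(C)C(C)(C)C)cc1 | intermediate
26 | (Z)-4-hydroxycinnamic acid | OC(=O)/C=C\c1ccc(O)cc1 | intermediate
27 | 2-(trimethylsilyl)ethyl 15-[(Z)-4-hydroxycinnamoyloxy]eudesma-3,11(13)-dien-12-oate | C=C(C(=O)OCC[Si](C)(C)C)[C@@H]1CC[C@@]2(C)CCC=C(COC(=O)/C=C\c3ccc(O)cc3)[C@@H]2C1 | intermediate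
28 | 15-[(Z)-4-hydroxycinnamoyloxy]eudesma-3,11(13)-dien-12-oic acid (5α-H, 7β side chain, 10β-methyl) | C=C(C(=O)O)[C@@H]1CC[C@@]2(C)CCC=C(COC(=O)/C=C\c3ccc(O)cc3)[C@@H]2C1 | target

**Total step count:** 14 (steps 11 and 12 form a two-step branch).
**Longest linear sequence:** 12 (steps 1–10, 13, 14).

**Steps most likely to fail**

Step 5. The diazoalkane may lose nitrogen before it cycloadds and then collapse by 1,2-hydrogen shift to alkenes, the pyrazoline may tautomerise instead of extruding nitrogen, or facial selectivity on the cyclopentene may be poor. The fallback sets out from 4 and returns at 12 by forming the cyclopropane first and ring A second. Enone 4 would undergo an intermolecular 1,3-dipolar cycloaddition with 4-(tert-butyldimethylsilyloxy)-2-diazobutane, generated in the flask from the sodium salt of the corresponding tosylhydrazone; the diazo carbon should bond to the enone β-carbon C9 to give the 1-pyrazoline F1. Photolysis should give the cyclopropyl methyl ketone silyl ether F2; only the C10 epimer with the side chain cis to the acetyl group is carried on. Bu4NF would free the primary alcohol F3, and I2, PPh3 and imidazole would give the iodide F4. LiN(iPr)2 would then form the acetyl enolate, which closes ring A by six-membered intramolecular alkylation to give 12.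

Step 9. Chemoselectivity between the two enol triflates may be lost, so that both are carbonylated. The fallback sets out from 19 and returns at 21 by differentiating the two positions after, not during, the palladium chemistry. Exhaustive methoxycarbonylation (Pd(OAc)2, 1,3-bis(diphenylphosphino)propane, CO, MeOH, Et3N, DMF, 60 °C) would give the dimethyl diester F5. One equivalent of LiOH at 0 °C should hydrolyse only the less hindered acrylate ester to the mono-acid F6. Excess (iBu)2AlH at −78 °C would reduce the ring enoate while the acid is held as its aluminium carboxylate, giving the hydroxy acid F7. Heating with 2-(trimethylsilyl)ethyl 2,2,2-trichloroacetimidate in toluene, which esterifies acids but not alcohols, would return 21.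

Step 13. The Z double bond may isomerise through reversible phosphine addition to the enoate, and substitution may occur with allylic transposition or at the phenol. The fallback sets out from 21 and returns at 27 by carboxylate alkylation. CBr4 and PPh3 in CH2Cl2 at 0 °C would convert 21 into the allylic bromide F8 before any cinnamate is present. The acid 26, deprotonated only at the carboxyl group by KHCO3 in DMF in the dark, would then displace bromide to give 27.

**Further compounds**

F1 | step 5 | 1-pyrazoline from 4 and 4-(tert-butyldimethylsilyloxy)-2-diazobutane (diazo carbon on C9, nitrogen on C5, anti to the isopropenyl group) | CC(=O)[C@@]12C[C@@H](C(C)=C)C[C@@H]1[C@@](C)(CCO[Si](C)(C)C(C)(C)C)N=N2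
F2 | step 5 | 1-acetyl-6-endo-methyl-6-exo-[2-(tert-butyldimethylsilyloxy)ethyl]-3-(prop-1-en-2-yl)bicyclo[3.1.0]hexane, isopropenyl anti to the cyclopropane | CC(=O)[C@@]12C[C@@H](C(C)=C)C[C@@H]1[C@@]2(C)CCO[Si](C)(C)C(C)(C)C
F3 | step 5 | the corresponding primary alcohol | CC(=O)[C@@]12C[C@@H](C(C)=C)C[C@@H]1[C@@]2(C)CCO
F4 | step 5 | the corresponding primary iodide | CC(=O)[C@@]12C[C@@H](C(C)=C)C[C@@H]1[C@@]2(C)CCI
F5 | step 9 | dimethyl eudesma-3,11(13)-diene-12,15-dioate | C=C(C(=O)OC)[C@@H]1CC[C@@]2(C)CCC=C(C(=O)OC)[C@@H]2C1
F6 | step 9 | 15-methoxy-15-oxoeudesma-3,11(13)-dien-12-oic acid | C=C(C(=O)O)[C@@H]1CC[C@@]2(C)CCC=C(C(=O)OC)[C@@H]2C1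
F7 | step 9 | 15-hydroxyeudesma-3,11(13)-dien-12-oic acid | C=C(C(=O)O)[C@@H]1CC[C@@]2(C)CCC=C(CO)[C@@H]2C1
F8 | step 13 | 2-(trimethylsilyl)ethyl 15-bromoeudesma-3,11(13)-dien-12-oate | C=C(C(=O)OCC[Si](C)(C)C)[C@@H]1CC[C@@]2(C)CCC=C(CBr)[C@@H]2C1
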